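## Retrosynthetic overview

1. The target is reached from lactone 21 by protecting-group and acyl adjustments only (15-OAc, 2-O-angelate, free 8-OH).
2. The α-methylene-γ-butyrolactone ring (O–C6–C7–C11–C12) is read as CO2 inserted into the C6–C11 bond of a methylenecyclopropane (ring C6–C7–C11, exocyclic C11=C13). C6 is also allylic to the C4=C5 ring olefin, so this σ bond is at once the proximal bond of a methylenecyclopropane and a vinylcyclopropane bond. This is the feature that makes the key step possible.
3. The ten-membered carbocycle 18 is closed by ring-closing metathesis at C1=C10. The C4=C5 olefin comes from a Still–Gennari union of aldehyde 10 with phosphonate 16.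
4. Aldehyde 10 comes from (1R,2R)-Feist's acid, whose six carbons are C5, C6, C7, C8, C11 and C13 and whose two stereocentres become C6 and C7; C8 is set by catalytic asymmetric methallylation. Phosphonate 16 carries C2 from (R)-but-3-ene-1,2-diol.
5. Ring order: cyclopropane (bought), then the ten-membered ring (step 14), then the γ-lactone (step 17).

Key step: step 17

Remarks:
- Germacrane numbering is used in names: lactone O on C6, carbonyl C12, methylene C13 on C11, methyl C14 on C10, C15 on C4.
- Assumption: racemic Feist's acid is a catalogue compound (otherwise two steps from ethyl isodehydroacetate), and the (R)-amine is taken to give the less soluble salt with the (1R,2R)-acid; if the opposite holds, (S)-1-phenylethylamine is used.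
- From step 13 to step 17 all intermediates are 2-alkenyl-methylenecyclopropanes and are kept at or below 40 °C, in view of the thermal vinyl-methylenecyclopropane rearrangement.

## Route

Step 1
Reactants: 1 racemic Feist's acid (rac-trans-3-methylidenecyclopropane-1,2-dicarboxylic acid)
Product: 2 bis[(R)-1-phenylethylammonium] (1R,2R)-3-methylidenecyclopropane-1,2-dicarboxylate
Conditions: (R)-1-phenylethylamine (2 equiv), EtOH–H2O, crystallise to constant rotation
Reagents that add atoms: (R)-1-phenylethylamine, C[C@@H](N)c1ccccc1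
Why: Classical resolution by diastereomeric salt crystallisation should fix both ring stereocentres (later C6 and C7) of the C2-symmetric trans-diacid.

Step 2
Reactants: 2 bis[(R)-1-phenylethylammonium] (1R,2R)-dicarboxylate
Product: 3 (1R,2R)-3-methylidenecyclopropane-1,2-dicarboxylic acid
Conditions: 2 M HCl, EtOAc, 0 °C
Reagents that add atoms: none
Why: Acidification liberates the free diacid from its ammonium salt without touching the ring.

Step 3
Reactants: 3 (1R,2R)-3-methylidenecyclopropane-1,2-dicarboxylic acid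
Product: 4 [(1R,2R)-3-methylidenecyclopropane-1,2-diyl]dimethanol
Conditions: LiAlH4, THF, reflux
Reagents that add atoms: none
Why: Hydride reduction of carboxylic acids; the non-conjugated exocyclic olefin is inert to LiAlH4.

Step 4
Reactants: 4 [(1R,2R)-3-methylidenecyclopropane-1,2-diyl]dimethanol
Product: 5 [(1R,2R)-2-({[tert-butyl(dimethyl)silyl]oxy}methyl)-3-methylidenecyclopropyl]methanol
Conditions: NaH (1.0 equiv), THF, rt; TBSCl (1.0 equiv)
Reagents that add atoms: tert-butyldimethylsilyl chloride, CC(C)(C)[Si](C)(C)Cl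
Why: Monosilylation through the sparingly soluble monosodium alkoxide; C2 symmetry makes the two hydroxyls equivalent, so no regiochemical question arises.

Step 5
Reactants: 5 mono-TBS diol
Product: 6 (1R,2R)-2-({[tert-butyl(dimethyl)silyl]oxy}methyl)-3-methylidenecyclopropane-1-carbaldehyde
Conditions: TEMPO (10 mol %), PhI(OAc)2, CH2Cl2, rt
Reagents that add atoms: none
Why: Oxoammonium (TEMPO) oxidation of a primary alcohol to the aldehyde (C8) leaves the olefin and silyl ether alone.

Step 6
Reactants: 6 cyclopropanecarbaldehyde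
Product: 7 (1R)-1-[(1R,2R)-2-({[tert-butyl(dimethyl)silyl]oxy}methyl)-3-methylidenecyclopropyl]-3-methylbut-3-en-1-ol
Conditions: (R)-BINOL (20 mol %), Ti(OiPr)4 (10 mol %), 4 Å MS, methallylSnBu3, CH2Cl2, −20 °C
Reagents that add atoms: tributyl(2-methylallyl)stannane, C=C(C)C[Sn](CCCC)(CCCC)CCCC
Why: Keck asymmetric allylation; the BINOL–Ti catalyst should direct Re-face attack and so set C8 as R under catalyst control, adding C9, C10 and C14.

Step 7
Reactants: 7 homoallylic alcohol
Product: 8 4-methoxybenzyl ether of 7 (8-OPMB, primary OTBS)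
Conditions: NaH, PMBCl, Bu4NI (cat.), THF–DMF, 0 °C to rt
Reagents that add atoms: 4-methoxybenzyl chloride, COc1ccc(CCl)cc1
Why: Williamson etherification gives the C8 oxygen a group that is orthogonal to all silyl ethers and is removed last.

Step 8
Reactants: 8 PMB ether
Product: 9 {(1R,2R)-2-[(1R)-1-[(4-methoxybenzyl)oxy]-3-methylbut-3-en-1-yl]-3-methylidenecyclopropyl}methanol
Conditions: TBAF, THF, 0 °C to rt
Reagents that add atoms: none
Why: Fluoride desilylation frees the C5 hydroxyl; the PMB ether is stable.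

Step 9
Reactants: 9 primary alcohol
Product: 10 (1R,2R)-2-[(1R)-1-[(4-methoxybenzyl)oxy]-3-methylbut-3-en-1-yl]-3-methylidenecyclopropane-1-carbaldehyde
Conditions: TEMPO (10 mol %), PhI(OAc)2, CH2Cl2, rt
Reagents that add atoms: none
Why: TEMPO oxidation to the C5 aldehyde; the cyclopropane α-CH is not epimerised under these neutral conditions.

Step 10
Reactants: 11 (R)-but-3-ene-1,2-diol
Product: 12 (R)-1,2-bis{[tert-butyl(dimethyl)silyl]oxy}but-3-ene
Conditions: TBSCl (2.5 equiv), imidazole, DMF, rt
Reagents that add atoms: tert-butyldimethylsilyl chloride, CC(C)(C)[Si](C)(C)Cl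
Why: Standard silylation of both hydroxyls; the stereocentre (later C2) comes from the chiral pool.

Step 11
Reactants: 12 bis-TBS ether
Product: 13 (R)-2-{[tert-butyl(dimethyl)silyl]oxy}but-3-en-1-ol
Conditions: HF·pyridine, pyridine, THF, 0 °C
Reagents that add atoms: none
Why: Buffered HF cleaves the less hindered primary silyl ether selectively over the secondary allylic one.

Step 12
Reactants: 13 (R)-2-(TBSO)but-3-en-1-ol; 14 methyl 2-[bis(2,2,2-trifluoroethoxy)phosphoryl]acetate
Product: 16 methyl (4S)-2-[bis(2,2,2-trifluoroethoxy)phosphoryl]-4-{[tert-butyl(dimethyl)silyl]oxy}hex-5-enoate (both epimers at the phosphonate carbon), via primary triflate 15 (not isolated)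
Conditions: Tf2O, 2,6-lutidine, CH2Cl2, −78 °C; then sodium salt of 14 (NaH, THF), −20 °C to rt
Reagents that add atoms: none
Why: SN2 C-alkylation of the stabilised phosphonoacetate anion by a primary triflate builds C3–C4; the new phosphonate-bearing centre is stereorandom but becomes sp2 in step 13.

Step 13
Reactants: 10 cyclopropanecarbaldehyde; 16 phosphonate
Product: 17 methyl (2Z,4S)-4-{[tert-butyl(dimethyl)silyl]oxy}-2-({(1R,2R)-2-[(1R)-1-[(4-methoxybenzyl)oxy]-3-methylbut-3-en-1-yl]-3-methylidenecyclopropyl}methylidene)hex-5-enoate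
Conditions: KHMDS, 18-crown-6, THF, −78 °C
Reagents that add atoms: none
Why: Still–Gennari olefination; its kinetic Z-selectivity should place C6 cis to the ester carbon C15, which is the C4=C5 geometry of the target (C6 trans to C3 in the future ring).

Step 14
Reactants: 17 acyclic triene ester
Product: 18 macrocyclic enoate: trans-fused 11-methylidenebicyclo[8.1.0]undecadiene (ring C1–C10, cyclopropane C6–C7–C11), 1(10)Z, 4Z, C15 = CO2Me, (2S)-OTBS, (8R)-OPMB, 6R, 7R
Conditions: Grubbs II (10 mol %), CH2Cl2 (1 mM), 40 °C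
Reagents that add atoms: none
Why: Ring-closing metathesis between the C1 vinyl and C10 isopropenyl groups; the Z olefin is expected because an E-trisubstituted cyclodecene would be more strained, and the trisubstituted enoate and the hindered cyclopropylidene olefin are poor metathesis partners.

Step 15
Reactants: 18 macrocyclic enoate
Product: 19 macrocyclic allylic alcohol (C15 = CH2OH; otherwise as 18)
Conditions: DIBAL-H (2.5 equiv), CH2Cl2, −78 °C
Reagents that add atoms: none
Why: 1,2-Reduction of the enoate to the primary allylic alcohol; PMB and TBS ethers are stable.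

Step 16
Reactants: 19 macrocyclic allylic alcohol
Product: 20 (2S,6R,7R,8R)-2,15-bis{[tert-butyl(dimethyl)silyl]oxy}-8-[(4-methoxybenzyl)oxy] macrocyclic methylenecyclopropane (1(10)Z, 4Z)
Conditions: TBSCl, imidazole, DMF, rt
Reagents that add atoms: tert-butyldimethylsilyl chloride, CC(C)(C)[Si](C)(C)Cl
Why: Silylation leaves every oxygen as an ether, so that no allylic ester is offered to Pd(0) in step 17.

Step 17
Reactants: 20 macrocyclic methylenecyclopropane
Product: 21 (2S,6R,7R,8R)-2,15-bis{[tert-butyl(dimethyl)silyl]oxy}-8-[(4-methoxybenzyl)oxy]germacra-1(10)Z,4Z,11(13)-trien-12,6-olide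
Conditions: Pd2(dba)3·CHCl3 (5 mol %), PCy3 (20 mol %), CO2 (30 bar), toluene–DMSO 4:1, 40 °C
Reagents that add atoms: carbon dioxide, O=C=O
Why: Proposed new method: Pd(0) should insert into the strained C6–C11 σ bond, which is both the proximal bond of the methylenecyclopropane and a vinylcyclopropane bond, to give a σ-alkenyl (C11)/η3-allyl (C6–C5–C4) palladacycle; CO2 then inserts into the nucleophilic Pd–C(sp2) bond (C11–C12) and C6–O reductive elimination from the six-membered palladalactone closes the ring. The closest known reaction type is the Pd(0)-catalysed [3+2] cycloaddition of methylenecyclopropanes with CO2 to γ-butyrolactones, supported by CO2 insertion into alkenyl–Pd bonds and carboxylate capture of π-allyl-Pd as in butadiene/CO2 telomerisation. The γ-lactone closes as a formal [3+2] σ-bond insertion, that is a five-membered C–O closure onto the allyl terminus C6. C6 is the only stereocentre touched: insertion and reductive elimination on the same face (or anti ionisation followed by anti carboxylate attack) both give retention, so the trans cyclopropane from Feist's acid is copied onto the trans-fused lactone (6R), with C7 untouched and the 4Z olefin kept because the allyl unit stays syn within the ring. The step needs cleavage of C6–C11 in preference to the distal C6–C7 bond (the usual trimethylenemethane mode) and to C7–C11, which the allyl stabilisation at C6 and the strong Pd–C(sp2) bond should secure. It also needs CO2 capture to outrun C11–C4 reductive elimination (vinylcyclopropane to methylenecyclopentene), hence the CO2 pressure, the basic phosphine and the 40 °C ceiling.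

Step 18
Reactants: 21 bis-TBS lactone
Product: 22 (2S,6R,7R,8R)-2,15-dihydroxy-8-[(4-methoxybenzyl)oxy]germacra-1(10)Z,4Z,11(13)-trien-12,6-olide
Conditions: HF·pyridine, pyridine, THF, 0 °C to rt
Reagents that add atoms: none
Why: Fluoride desilylation of both TBS ethers; the PMB ether and the α-methylene lactone should survive buffered HF.

Step 19
Reactants: 22 diol
Product: 23 15-acetate of 22 (2-OH free)
Conditions: AcCl (1.05 equiv), 2,4,6-collidine, CH2Cl2, −78 °C
Reagents that add atoms: acetyl chloride, CC(=O)Cl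
Why: Low-temperature acylation with a hindered base should select the primary allylic alcohol over the secondary one.

Step 20
Reactants: 23 15-acetate
Product: 24 (2S,6R,7R,8R)-15-acetoxy-2-(angeloyloxy)-8-[(4-methoxybenzyl)oxy]germacra-1(10)Z,4Z,11(13)-trien-12,6-olide
Conditions: angelic acid, 2,4,6-trichlorobenzoyl chloride, Et3N, toluene, rt; then 23, 70 °C
Reagents that add atoms: angelic acid, C/C=C(/C)C(=O)O
Why: Yamaguchi-type mixed-anhydride esterification run without a nucleophilic catalyst, so that no reversible conjugate addition can isomerise the (Z)-angelate to the tiglate.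

Step 21
Reactants: 24 PMB ether
Product: 25 target, (2S,6R,7R,8R)-15-acetoxy-2-(angeloyloxy)-8-hydroxygermacra-1(10)Z,4Z,11(13)-trien-12,6-olide
Conditions: DDQ, CH2Cl2–pH 7 buffer (10:1), 0 °C to rt
Reagents that add atoms: none
Why: Oxidative PMB cleavage frees the C8 hydroxyl; the esters, the lactone and the trisubstituted olefins are not oxidised by DDQ under buffered conditions.

## Compound list

1 | racemic Feist's acid (rac-trans-3-methylidenecyclopropane-1,2-dicarboxylic acid, both enantiomers shown) | C=C1[C@H](C(=O)O)[C@H]1C(=O)O.C=C1[C@@H](C(=O)O)[C@@H]1C(=O)O | starting material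
2 | bis[(R)-1-phenylethylammonium] (1R,2R)-3-methylidenecyclopropane-1,2-dicarboxylate | C=C1[C@H](C(=O)[O-])[C@H]1C(=O)[O-].C[C@@H]([NH3+])c1ccccc1.C[C@@H]([NH3+])c1ccccc1 | intermediate
3 | (1R,2R)-3-methylidenecyclopropane-1,2-dicarboxylic acid | C=C1[C@H](C(=O)O)[C@H]1C(=O)O | intermediate
4 | [(1R,2R)-3-methylidenecyclopropane-1,2-diyl]dimethanol | C=C1[C@H](CO)[C@H]1CO | intermediate
5 | [(1R,2R)-2-({[tert-butyl(dimethyl)silyl]oxy}methyl)-3-methylidenecyclopropyl]methanol | C=C1[C@H](CO[Si](C)(C)C(C)(C)C)[C@H]1CO | intermediate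
6 | (1R,2R)-2-({[tert-butyl(dimethyl)silyl]oxy}methyl)-3-methylidenecyclopropane-1-carbaldehyde | C=C1[C@H](CO[Si](C)(C)C(C)(C)C)[C@H]1C=O | intermediate
7 | (1R)-1-[(1R,2R)-2-(TBSO-methyl)-3-methylidenecyclopropyl]-3-methylbut-3-en-1-ol | C=C1[C@H](CO[Si](C)(C)C(C)(C)C)[C@H]1[C@H](O)CC(C)=C | intermediate
8 | 4-methoxybenzyl ether of 7 | C=C1[C@H](CO[Si](C)(C)C(C)(C)C)[C@H]1[C@H](OCc2ccc(OC)cc2)CC(C)=C | intermediate
9 | {(1R,2R)-2-[(1R)-1-[(4-methoxybenzyl)oxy]-3-methylbut-3-en-1-yl]-3-methylidenecyclopropyl}methanol | C=C1[C@H](CO)[C@H]1[C@H](OCc2ccc(OC)cc2)CC(C)=C | intermediate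
10 | (1R,2R)-2-[(1R)-1-[(4-methoxybenzyl)oxy]-3-methylbut-3-en-1-yl]-3-methylidenecyclopropane-1-carbaldehyde | C=C1[C@H](C=O)[C@H]1[C@H](OCc2ccc(OC)cc2)CC(C)=C | intermediate
11 | (R)-but-3-ene-1,2-diol | OC[C@H](O)C=C | starting material
12 | (R)-1,2-bis{[tert-butyl(dimethyl)silyl]oxy}but-3-ene | CC(C)(C)[Si](C)(C)OC[C@H](O[Si](C)(C)C(C)(C)C)C=C | intermediate
13 | (R)-2-{[tert-butyl(dimethyl)silyl]oxy}but-3-en-1-ol | OC[C@H](O[Si](C)(C)C(C)(C)C)C=C | intermediate
14 | methyl 2-[bis(2,2,2-trifluoroethoxy)phosphoryl]acetate | COC(=O)CP(=O)(OCC(F)(F)F)OCC(F)(F)F | starting material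
15 | (R)-2-{[tert-butyl(dimethyl)silyl]oxy}but-3-en-1-yl trifluoromethanesulfonate | O=S(=O)(OC[C@H](O[Si](C)(C)C(C)(C)C)C=C)C(F)(F)F | intermediate
16 | methyl (4S)-2-[bis(2,2,2-trifluoroethoxy)phosphoryl]-4-{[tert-butyl(dimethyl)silyl]oxy}hex-5-enoate (epimers at C2 of the hexenoate) | COC(=O)C(C[C@H](O[Si](C)(C)C(C)(C)C)C=C)P(=O)(OCC(F)(F)F)OCC(F)(F)F | intermediate
17 | methyl (2Z,4S)-4-(TBSO)-2-({(1R,2R)-2-[(1R)-1-(PMBO)-3-methylbut-3-en-1-yl]-3-methylidenecyclopropyl}methylidene)hex-5-enoate | C=C1[C@H](/C=C(/C[C@H](O[Si](C)(C)C(C)(C)C)C=C)C(=O)OC)[C@H]1[C@H](OCc2ccc(OC)cc2)CC(C)=C | intermediate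
18 | macrocyclic enoate, trans-fused 11-methylidenebicyclo[8.1.0]undecadiene, 1(10)Z, 4Z, C15 = CO2Me, (2S)-OTBS, (8R)-OPMB, 6R, 7R | C=C1[C@@H]2/C=C(\C(=O)OC)C[C@H](O[Si](C)(C)C(C)(C)C)/C=C(/C)C[C@@H](OCc3ccc(OC)cc3)[C@@H]12 | intermediate
19 | macrocyclic allylic alcohol (C15 = CH2OH; otherwise as 18) | C=C1[C@@H]2/C=C(\CO)C[C@H](O[Si](C)(C)C(C)(C)C)/C=C(/C)C[C@@H](OCc3ccc(OC)cc3)[C@@H]12 | intermediate
20 | (2S,6R,7R,8R)-2,15-bis(TBSO)-8-(PMBO) macrocyclic methylenecyclopropane, 1(10)Z, 4Z | C=C1[C@@H]2/C=C(\CO[Si](C)(C)C(C)(C)C)C[C@H](O[Si](C)(C)C(C)(C)C)/C=C(/C)C[C@@H](OCc3ccc(OC)cc3)[C@@H]12 | intermediate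
21 | (2S,6R,7R,8R)-2,15-bis(TBSO)-8-(PMBO)germacra-1(10)Z,4Z,11(13)-trien-12,6-olide | C=C1C(=O)O[C@@H]2/C=C(\CO[Si](C)(C)C(C)(C)C)C[C@H](O[Si](C)(C)C(C)(C)C)/C=C(/C)C[C@@H](OCc3ccc(OC)cc3)[C@@H]12 | intermediate
22 | (2S,6R,7R,8R)-2,15-dihydroxy-8-(PMBO)germacra-1(10)Z,4Z,11(13)-trien-12,6-olide | C=C1C(=O)O[C@@H]2/C=C(\CO)C[C@H](O)/C=C(/C)C[C@@H](OCc3ccc(OC)cc3)[C@@H]12 | intermediate
23 | (2S,6R,7R,8R)-15-acetoxy-2-hydroxy-8-(PMBO)germacra-1(10)Z,4Z,11(13)-trien-12,6-olide | C=C1C(=O)O[C@@H]2/C=C(\COC(C)=O)C[C@H](O)/C=C(/C)C[C@@H](OCc3ccc(OC)cc3)[C@@H]12 | intermediate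
24 | (2S,6R,7R,8R)-15-acetoxy-2-(angeloyloxy)-8-(PMBO)germacra-1(10)Z,4Z,11(13)-trien-12,6-olide | C=C1C(=O)O[C@@H]2/C=C(\COC(C)=O)C[C@H](OC(=O)/C(C)=C\C)/C=C(/C)C[C@@H](OCc3ccc(OC)cc3)[C@@H]12 | intermediate
25 | (2S,6R,7R,8R)-15-acetoxy-2-(angeloyloxy)-8-hydroxygermacra-1(10)Z,4Z,11(13)-trien-12,6-olide | C=C1C(=O)O[C@@H]2/C=C(\COC(C)=O)C[C@H](OC(=O)/C(C)=C\C)/C=C(/C)C[C@@H](O)[C@@H]12 | target

## Step count and risks

Total steps: 21. Longest linear sequence: 18 (steps 1–9 and 13–21).

**Step 17 (key step, proposed new method).** The ring opening may take the distal, trimethylenemethane course. The palladacycle may also collapse by C–C reductive elimination or β-hydride loss before CO2 is captured, or C6 may lose its configuration through π–σ–π isomerisation.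
Fallback with known chemistry, setting out from 20 and coming back at 21:
- Platinum(0)-catalysed diboration with B2pin2 (Pt(PPh3)4, toluene, 50 °C), a known reaction of methylenecyclopropanes that cleaves the proximal ring bond, should give the 11-boryl-alkenyl/6-boryl macrocycle F1 with retention at C6.
- Perborate oxidation (NaBO3·4H2O, THF–H2O) of both C–B bonds should give the 6-hydroxy-7-acetyl macrocycle F2.
- Kinetic enolisation at the methyl group of the dianion (LiHMDS 2.2 equiv, Comins' reagent, THF, −78 °C) should give the hydroxy enol triflate F3.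
- Carbonylative lactonisation (Pd(PPh3)4, CO 1 atm, Et3N, MeCN, rt) should close 21. The C6 configuration is carried through unchanged, and the lactone is closed at O–C12 instead of O–C6.

**Step 14 (ring-closing metathesis).** Oligomerisation may win over closure of the strained trans-bicyclo[8.1.0] ring, the E olefin may form, or the ruthenium carbene may engage the strained exocyclic olefin.
Fallback that inverts the order of ring closure and CO2 insertion, setting out from 17 and coming back at 21:
- DIBAL-H reduction of 17 should give the acyclic allylic alcohol F4.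
- Silylation (TBSCl, imidazole) should give the acyclic bis-TBS methylenecyclopropane F5.
- The step 17 carboxylation, applied to F5, should give the acyclic trans-α-methylene-γ-butyrolactone F6.
- The ten-membered ring is then closed by metathesis on F6, where the cyclopropane strain is gone, the lactone acts as a turn element and its electron-poor methylene is inert to the catalyst, to give 21.

**Step 6 (asymmetric methallylation).** Facial selectivity may be poor if catalyst and substrate are mismatched, and addition to the hindered, cyclopropane-conjugated aldehyde may be sluggish.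
Fallback that replaces catalyst-controlled C–C bond formation by catalyst-controlled ketone reduction, setting out from 6 and coming back at 7:
- Uncatalysed addition of methallylmagnesium chloride (THF, −78 °C) should give the C8-epimeric alcohol mixture F7.
- Dess–Martin oxidation should give the β,γ-unsaturated ketone F8.
- (S)-Me-CBS with catecholborane (toluene, −78 °C; large group = cyclopropyl) should return 7 with the 8R configuration.

## Further compounds

F1 | step 17 | 11-(pinacolboryl)alkenyl 6-(pinacolboryl) macrocycle (proximal-bond diboration product of 20) | C=C(B1OC(C)(C)C(C)(C)O1)[C@H]1[C@H](B2OC(C)(C)C(C)(C)O2)/C=C(\CO[Si](C)(C)C(C)(C)C)C[C@H](O[Si](C)(C)C(C)(C)C)/C=C(/C)C[C@H]1OCc3ccc(OC)cc3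
F2 | step 17 | 6-hydroxy-7-acetyl macrocycle (β-hydroxy methyl ketone) | CC(=O)[C@H]1[C@H](O)/C=C(\CO[Si](C)(C)C(C)(C)C)C[C@H](O[Si](C)(C)C(C)(C)C)/C=C(/C)C[C@H]1OCc2ccc(OC)cc2
F3 | step 17 | 6-hydroxy-7-[1-(trifluoromethanesulfonyloxy)vinyl] macrocycle (enol triflate) | C=C(OS(=O)(=O)C(F)(F)F)[C@H]1[C@H](O)/C=C(\CO[Si](C)(C)C(C)(C)C)C[C@H](O[Si](C)(C)C(C)(C)C)/C=C(/C)C[C@H]1OCc2ccc(OC)cc2
F4 | step 14 | acyclic allylic alcohol (C15 = CH2OH analogue of 17) | C=C1[C@H](/C=C(/C[C@H](O[Si](C)(C)C(C)(C)C)C=C)CO)[C@H]1[C@H](OCc2ccc(OC)cc2)CC(C)=C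
F5 | step 14 | acyclic bis-TBS methylenecyclopropane | C=C1[C@H](/C=C(/C[C@H](O[Si](C)(C)C(C)(C)C)C=C)CO[Si](C)(C)C(C)(C)C)[C@H]1[C@H](OCc2ccc(OC)cc2)CC(C)=C
F6 | step 14 | acyclic trans-α-methylene-γ-butyrolactone (ring-closing metathesis precursor) | C=C1C(=O)O[C@H](/C=C(/C[C@H](O[Si](C)(C)C(C)(C)C)C=C)CO[Si](C)(C)C(C)(C)C)[C@H]1[C@H](OCc2ccc(OC)cc2)CC(C)=C
F7 | step 6 | C8-epimeric mixture of homoallylic alcohol 7 | C=C1[C@H](CO[Si](C)(C)C(C)(C)C)[C@H]1C(O)CC(C)=C
F8 | step 6 | 1-[(1R,2R)-2-(TBSO-methyl)-3-methylidenecyclopropyl]-3-methylbut-3-en-1-one | C=C1[C@H](CO[Si](C)(C)C(C)(C)C)[C@H]1C(=O)CC(C)=C
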